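**Plan**

1. Retrosynthesis: the C1'–C2 aryl–pyrone bond is cut first (last C–C bond made), then C7''–C8'' (aldol) and the O4'–C8'' ether bond (phenol O-alkylation with a two-carbon acid); in the other half O1–C2 and C2–C3 of the pyrone are cut (one-carbon unit on an acetophenone).
2. Forward: ring C closes on a dibenzylated phloroacetophenone to give a 5,7-dibenzyloxychromone with a free C2–H. Separately, 4-bromo-2,6-dimethoxyphenol (ring B) is O-alkylated, the C7''–C8'' bond is made by an auxiliary-controlled aldol reaction, and the bromide is turned into a boronic acid.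
3. Key event: oxidative boron-Heck union of that boronic acid with the unfunctionalised chromone. The enabling feature is the C2=C3 bond of γ-pyrone ring C, a vinylogous-ester double bond polarised by O1 and the C4 carbonyl. An aryl–palladium species delivers the aryl group to C2, and the C4 carbonyl makes the C3–palladium bond an enolate that can epimerise and lose the C2 hydrogen. The flavone therefore forms at its final oxidation level; boron is the only activating group and leaves in the same step.
4. Stereochemistry: C7'' and C8'' are both set in the single Evans syn-aldol step under control of (R)-4-benzyl-1,3-oxazolidin-2-one (threo, 7''S,8''S); no later step makes or breaks a bond at either center.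
5. End game: fluoride removes two silyl ethers, then hydrogenolysis removes three benzyl ethers.

Key step: step 9

Remark: (7''S,8''S) is the threo (syn-aldol) arrangement written in the SMILES; C8'' is labelled R while C9'' is an imide carbonyl and S once C9'' is CH2O, with no change in space. The five numbered starting materials are taken as catalogue chemicals.

**Route**

Step 1
Reactants: 1 2',4',6'-trihydroxyacetophenone [1-(2,4,6-trihydroxyphenyl)ethan-1-one]
Product: 2 1-[2,4-bis(benzyloxy)-6-hydroxyphenyl]ethan-1-one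
Conditions: BnBr (2.1 equiv), K2CO3 (2.2 equiv), acetone, reflux
Reagents that add atoms: benzyl bromide, BrCc1ccccc1
Why: Williamson etherification, in which the 4-OH and one of the two equivalent ortho-OH groups are alkylated while the last ortho-OH stays hydrogen-bonded to the acetyl carbonyl and should be too weakly nucleophilic to react.

Step 2
Reactants: 2 1-[2,4-bis(benzyloxy)-6-hydroxyphenyl]ethan-1-one
Product: 4 5,7-bis(benzyloxy)-4H-chromen-4-one, via enaminone 3 (not isolated)
Conditions: Me2NCH(OMe)2 (3 equiv), toluene, 100 °C; evaporate; conc. aq. HCl, CH2Cl2, 40 °C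
Reagents that add atoms: N,N-dimethylformamide dimethyl acetal, COC(OC)N(C)C
Why: Condensation of the methyl ketone with the amide acetal gives the vinylogous amide, and acid then triggers 6-endo-trig addition of the phenol oxygen to the β-carbon and loss of dimethylamine (enaminone route to chromones), which closes ring C without forming a stereocenter.

Step 3
Reactants: 5 4-bromo-2,6-dimethoxyphenol; 6 bromoacetic acid
Product: 7 2-(4-bromo-2,6-dimethoxyphenoxy)acetic acid
Conditions: NaH (2.2 equiv), THF, 0 °C → reflux; then 1 M aq. HCl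
Reagents that add atoms: none
Why: Williamson etherification, in which the sodium phenoxide displaces bromide from the unhindered primary carbon of sodium bromoacetate by SN2, a reaction that should tolerate the two ortho methoxy groups.

Step 4
Reactants: 7 2-(4-bromo-2,6-dimethoxyphenoxy)acetic acid; 8 (R)-4-benzyl-1,3-oxazolidin-2-one
Product: 10 (R)-4-benzyl-3-[2-(4-bromo-2,6-dimethoxyphenoxy)acetyl]-1,3-oxazolidin-2-one, via mixed pivalic anhydride 9 (not isolated)
Conditions: t-BuCOCl (1.1 equiv), Et3N (2.5 equiv), THF, −20 °C; then 8, LiCl (1.1 equiv), −20 °C → rt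
Reagents that add atoms: none
Why: N-acylation of the oxazolidinone through a mixed anhydride, in which the LiCl/Et3N-activated carbamate nitrogen attacks the less hindered aryloxyacetyl carbonyl because the tert-butyl group shields the other one.

Step 5
Reactants: 10 (R)-4-benzyl-3-[2-(4-bromo-2,6-dimethoxyphenoxy)acetyl]-1,3-oxazolidin-2-one; 11 4-(benzyloxy)benzaldehyde
Product: 14 (4R)-4-benzyl-3-[(2R,3S)-3-[4-(benzyloxy)phenyl]-2-(4-bromo-2,6-dimethoxyphenoxy)-3-hydroxypropanoyl]-1,3-oxazolidin-2-one, via Z-boron enolate 12 (not isolated), via boron aldolate 13 (not isolated)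
Conditions: Bu2BOTf (1.2 equiv), i-Pr2NEt (1.4 equiv), CH2Cl2, 0 °C; 11 (1.2 equiv), −78 → 0 °C; pH 7 buffer, MeOH, 30% aq. H2O2, 0 °C
Reagents that add atoms: none
Why: Evans syn-aldol reaction, in which soft enolisation gives the Z-boron enolate that adds to the aldehyde through a chair Zimmerman–Traxler transition state with the oxazolidinone carbonyl dipole turned away, so the aldehyde should approach the enolate face opposite the benzyl group and set C8'' (2R in the imide) and C7'' (3S) together in the syn (threo) relationship.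

Step 6
Reactants: 14 the syn-aldol adduct of step 5
Product: 15 (1S,2S)-1-[4-(benzyloxy)phenyl]-2-(4-bromo-2,6-dimethoxyphenoxy)propane-1,3-diol
Conditions: NaBH4 (4 equiv), THF/H2O (4:1), 0 °C → rt
Reagents that add atoms: none
Why: Borohydride reductive cleavage of the N-acyloxazolidinone, in which hydride adds to the more electrophilic exocyclic carbonyl, the hemiaminal collapses to the aldehyde and this is reduced to the primary alcohol, so both stereocenters should pass unchanged and the auxiliary is released.

Step 7
Reactants: 15 (1S,2S)-1-[4-(benzyloxy)phenyl]-2-(4-bromo-2,6-dimethoxyphenoxy)propane-1,3-diol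
Product: 16 (1S,2S)-1-[4-(benzyloxy)phenyl]-2-(4-bromo-2,6-dimethoxyphenoxy)-1,3-bis[(tert-butyldimethylsilyl)oxy]propane
Conditions: TBSOTf (2.5 equiv), 2,6-lutidine (4 equiv), CH2Cl2, −78 → 0 °C
Reagents that add atoms: tert-butyldimethylsilyl triflate, CC(C)(C)[Si](C)(C)OS(=O)(=O)C(F)(F)F
Why: Silyl ether formation with a silyl triflate and a hindered pyridine base should cap both hydroxyls, which would otherwise quench the aryllithium of step 8 and expose the benzylic alcohol to oxidation by divalent palladium in step 9.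

Step 8
Reactants: 16 the bis-silyl ether of step 7
Product: 19 [4-({(1S,2S)-1-[4-(benzyloxy)phenyl]-1,3-bis[(tert-butyldimethylsilyl)oxy]propan-2-yl}oxy)-3,5-dimethoxyphenyl]boronic acid, via aryllithium 17 (not isolated), via lithium triisopropoxyborate 18 (not isolated)
Conditions: B(Oi-Pr)3 (1.5 equiv), then n-BuLi (1.15 equiv) dropwise, THF/toluene, −78 °C; 1 M aq. HCl to pH 5, 0 °C
Reagents that add atoms: triisopropyl borate, CC(C)OB(OC(C)C)OC(C)C; water, O
Why: Bromine–lithium exchange, which at −78 °C should be much faster than deprotonation or attack of butyllithium on the borate, followed by in-situ trapping of the aryllithium by the borate ester and mild hydrolysis (electrophilic borylation of an organolithium).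

Step 9
Reactants: 19 the arylboronic acid of step 8; 4 5,7-bis(benzyloxy)-4H-chromen-4-one
Product: 20 5,7-bis(benzyloxy)-2-[4-({(1S,2S)-1-[4-(benzyloxy)phenyl]-1,3-bis[(tert-butyldimethylsilyl)oxy]propan-2-yl}oxy)-3,5-dimethoxyphenyl]-4H-chromen-4-one
Conditions: Pd(O2CCF3)2 (10 mol %), 5-nitro-1,10-phenanthroline (20 mol %), O2 (1 atm), DMSO, 90 °C; 4 (2 equiv), 19 added in portions
Reagents that add atoms: none
Why: Oxidative boron-Heck reaction: the aryl group of 19 passes from boron to phenanthroline-ligated divalent palladium, the aryl–palladium bond adds syn across the C2=C3 bond of the γ-pyrone ring of 4 with the aryl group going to C2 (the β-carbon of the vinylogous ester, made electrophilic by O1 and the C4 carbonyl), the C3-bound palladium enolate epimerises through its oxygen-bound form so that β-hydride elimination of the C2 hydrogen restores the pyrone, and O2 reoxidises the zerovalent palladium. The closest known reaction type is the palladium-catalysed oxidative coupling of arylboronic acids with chromones and chromanones to give flavones. No ring is closed and no stereocenter is formed, and C7'' and C8'' carry neither an acidic hydrogen nor a free hydroxyl, so they should pass unchanged. The step needs arylation at C2 and not at C3, which the polarity of the enone double bond secures, and elimination in place of protonation of the palladium enolate, which the aprotic oxidising medium should favour. The silyl ethers keep the benzylic C7'' oxygen from being oxidised, and the excess of the cheap chromone 4 should offset loss of 19 by homocoupling or protodeboronation.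

Step 10
Reactants: 20 the fully protected flavonolignan of step 9
Product: 21 5,7-bis(benzyloxy)-2-[4-({(1S,2S)-1-[4-(benzyloxy)phenyl]-1,3-dihydroxypropan-2-yl}oxy)-3,5-dimethoxyphenyl]-4H-chromen-4-one
Conditions: HF·pyridine, pyridine, THF, 0 °C → rt
Reagents that add atoms: none
Why: Fluoride-mediated desilylation under buffered conditions should cleave both Si–O bonds (driven by the strong Si–F bond) without ionising the benzylic C7''–O bond or touching the benzyl ethers and the flavone.

Step 11
Reactants: 21 the tri-O-benzyl diol of step 10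
Product: 22 (-)-(7''S,8''S)-4'',5,7-trihydroxy-3',5'-dimethoxy-4',8''-oxyflavonolignan-7'',9''-diol
Conditions: H2 (1 atm), Pd/C (10 wt %), THF/EtOAc, rt
Reagents that add atoms: none
Why: Catalytic hydrogenolysis should cleave the three aryl benzyl ethers much faster than the secondary benzylic C7''–OH bond or the conjugated C2=C3 bond in a neutral aprotic solvent, releasing the target with both stereocenters intact.

**Compound list**

1 | 2',4',6'-trihydroxyacetophenone | CC(=O)c1c(O)cc(O)cc1O | starting material
2 | 1-[2,4-bis(benzyloxy)-6-hydroxyphenyl]ethan-1-one | CC(=O)c1c(O)cc(OCc2ccccc2)cc1OCc1ccccc1 | intermediate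
3 | (E)-1-[2,4-bis(benzyloxy)-6-hydroxyphenyl]-3-(dimethylamino)prop-2-en-1-one (enaminone, not isolated) | CN(C)/C=C/C(=O)c1c(O)cc(OCc2ccccc2)cc1OCc1ccccc1 | intermediate
4 | 5,7-bis(benzyloxy)-4H-chromen-4-one | O=c1ccoc2cc(OCc3ccccc3)cc(OCc3ccccc3)c12 | intermediate
5 | 4-bromo-2,6-dimethoxyphenol | COc1cc(Br)cc(OC)c1O | starting material
6 | bromoacetic acid | OC(=O)CBr | starting material
7 | 2-(4-bromo-2,6-dimethoxyphenoxy)acetic acid | COc1cc(Br)cc(OC)c1OCC(=O)O | intermediate
8 | (R)-4-benzyl-1,3-oxazolidin-2-one | O=C1N[C@H](Cc2ccccc2)CO1 | starting material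
9 | 2-(4-bromo-2,6-dimethoxyphenoxy)acetic pivalic anhydride (not isolated) | COc1cc(Br)cc(OC)c1OCC(=O)OC(=O)C(C)(C)C | intermediate
10 | (R)-4-benzyl-3-[2-(4-bromo-2,6-dimethoxyphenoxy)acetyl]-1,3-oxazolidin-2-one | COc1cc(Br)cc(OC)c1OCC(=O)N1[C@H](Cc2ccccc2)COC1=O | intermediate
11 | 4-(benzyloxy)benzaldehyde | O=Cc1ccc(OCc2ccccc2)cc1 | starting material
12 | Z-dibutylboron enolate of 10, aryloxy and boryloxy groups cis (not isolated) | COc1cc(Br)cc(OC)c1O/C=C(\OB(CCCC)CCCC)N1[C@H](Cc2ccccc2)COC1=O | intermediate
13 | O-dibutylboryl aldolate of 14 (not isolated) | COc1cc(Br)cc(OC)c1O[C@@H](C(=O)N1[C@H](Cc2ccccc2)COC1=O)[C@@H](OB(CCCC)CCCC)c1ccc(OCc2ccccc2)cc1 | intermediate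
14 | (4R)-4-benzyl-3-[(2R,3S)-3-[4-(benzyloxy)phenyl]-2-(4-bromo-2,6-dimethoxyphenoxy)-3-hydroxypropanoyl]-1,3-oxazolidin-2-one | COc1cc(Br)cc(OC)c1O[C@@H](C(=O)N1[C@H](Cc2ccccc2)COC1=O)[C@@H](O)c1ccc(OCc2ccccc2)cc1 | intermediate
15 | (1S,2S)-1-[4-(benzyloxy)phenyl]-2-(4-bromo-2,6-dimethoxyphenoxy)propane-1,3-diol | COc1cc(Br)cc(OC)c1O[C@@H](CO)[C@@H](O)c1ccc(OCc2ccccc2)cc1 | intermediate
16 | (1S,2S)-1-[4-(benzyloxy)phenyl]-2-(4-bromo-2,6-dimethoxyphenoxy)-1,3-bis[(tert-butyldimethylsilyl)oxy]propane | COc1cc(Br)cc(OC)c1O[C@@H](CO[Si](C)(C)C(C)(C)C)[C@@H](O[Si](C)(C)C(C)(C)C)c1ccc(OCc2ccccc2)cc1 | intermediate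
17 | aryllithium from 16, lithium in place of bromine (not isolated) | COc1cc([Li])cc(OC)c1O[C@@H](CO[Si](C)(C)C(C)(C)C)[C@@H](O[Si](C)(C)C(C)(C)C)c1ccc(OCc2ccccc2)cc1 | intermediate
18 | lithium aryl(triisopropoxy)borate from 17 (not isolated) | COc1cc([B-](OC(C)C)(OC(C)C)OC(C)C)cc(OC)c1O[C@@H](CO[Si](C)(C)C(C)(C)C)[C@@H](O[Si](C)(C)C(C)(C)C)c1ccc(OCc2ccccc2)cc1.[Li+] | intermediate
19 | [4-({(1S,2S)-1-[4-(benzyloxy)phenyl]-1,3-bis[(tert-butyldimethylsilyl)oxy]propan-2-yl}oxy)-3,5-dimethoxyphenyl]boronic acid | COc1cc(B(O)O)cc(OC)c1O[C@@H](CO[Si](C)(C)C(C)(C)C)[C@@H](O[Si](C)(C)C(C)(C)C)c1ccc(OCc2ccccc2)cc1 | intermediate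
20 | 5,7-bis(benzyloxy)-2-[4-({(1S,2S)-1-[4-(benzyloxy)phenyl]-1,3-bis[(tert-butyldimethylsilyl)oxy]propan-2-yl}oxy)-3,5-dimethoxyphenyl]-4H-chromen-4-one | COc1cc(-c2cc(=O)c3c(OCc4ccccc4)cc(OCc4ccccc4)cc3o2)cc(OC)c1O[C@@H](CO[Si](C)(C)C(C)(C)C)[C@@H](O[Si](C)(C)C(C)(C)C)c1ccc(OCc2ccccc2)cc1 | intermediate
21 | 5,7-bis(benzyloxy)-2-[4-({(1S,2S)-1-[4-(benzyloxy)phenyl]-1,3-dihydroxypropan-2-yl}oxy)-3,5-dimethoxyphenyl]-4H-chromen-4-one | COc1cc(-c2cc(=O)c3c(OCc4ccccc4)cc(OCc4ccccc4)cc3o2)cc(OC)c1O[C@@H](CO)[C@@H](O)c1ccc(OCc2ccccc2)cc1 | intermediate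
22 | (-)-(7''S,8''S)-4'',5,7-trihydroxy-3',5'-dimethoxy-4',8''-oxyflavonolignan-7'',9''-diol | COc1cc(-c2cc(=O)c3c(O)cc(O)cc3o2)cc(OC)c1O[C@@H](CO)[C@@H](O)c1ccc(O)cc1 | target

**Count and risks**

Total step count: 11. Longest linear sequence: 9 steps (steps 3 to 11, from 4-bromo-2,6-dimethoxyphenol); the chromone branch (steps 1 and 2) joins at step 9.

Step 9 (key coupling). Transmetalation may be outrun by oxidative homocoupling, protodeboronation or oxidation of the electron-rich boronic acid, or the palladium enolate may be protonated faster than it eliminates, so that the reaction halts at the saturated stage. The fallback separates aryl transfer from oxidation. It sets out from 19 and 4: a rhodium-catalysed 1,4-addition of Hayashi–Miyaura type ([Rh(OH)(cod)]2, dioxane/H2O, 60 °C, no oxidant present) should give the 2-aryl-5,7-bis(benzyloxy)chroman-4-one (flavanone, both C2 epimers, which does not matter) F1. A separate palladium-catalysed aerobic α,β-dehydrogenation of this ketone (Pd(O2CCF3)2, DMSO as ligand, O2, EtOAc, 60 °C), now free of any boron species, should then give 20, where the route is rejoined.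

Step 11 (hydrogenolysis). Over-reduction may occur: cleavage of the benzylic C7''–O bond once the para-phenol is unmasked, or saturation of the C2=C3 bond before the hindered 5-O-benzyl ether has gone. The fallback changes the order so that the benzylic oxygen stays masked as a bulky, non-ionisable silyl ether during the reduction. It sets out from 20: hydrogenolysis (H2, Pd/C, THF/EtOAc) should give the 7'',9''-bis-O-silyl triphenol F2, and HF·pyridine in THF/pyridine should then remove the two silyl groups to reach 22 directly.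

Step 5 (aldol). Syn and facial selectivity may erode, or enolisation may stay incomplete, if the aryloxy and ortho-methoxy oxygens compete with the aldehyde for boron; retro-aldol cleavage during the oxidative work-up is a further risk. The fallback uses a chlorotitanium enolate of an N-acylthiazolidinethione and needs no oxidative work-up. It sets out from acid 7: coupling with (R)-4-benzyl-1,3-thiazolidine-2-thione (EDC·HCl, DMAP, CH2Cl2) should give the N-(aryloxyacetyl)thiazolidinethione F3. Enolisation with TiCl4, i-Pr2NEt and N-methylpyrrolidin-2-one in CH2Cl2 and addition of 11 at −78 °C should give, through the non-chelated chair transition state, the syn-aldol adduct of the same (2R,3S) sense F4. NaBH4 in THF/EtOH should then cleave the auxiliary and return the route at diol 15.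

**Further compounds**

F1 | step 9 | 5,7-bis(benzyloxy)-2-[4-({(1S,2S)-1-[4-(benzyloxy)phenyl]-1,3-bis[(tert-butyldimethylsilyl)oxy]propan-2-yl}oxy)-3,5-dimethoxyphenyl]chroman-4-one (both C2 epimers) | COc1cc(C2CC(=O)c3c(OCc4ccccc4)cc(OCc4ccccc4)cc3O2)cc(OC)c1O[C@@H](CO[Si](C)(C)C(C)(C)C)[C@@H](O[Si](C)(C)C(C)(C)C)c1ccc(OCc2ccccc2)cc1
F2 | step 11 | 2-[4-({(1S,2S)-1,3-bis[(tert-butyldimethylsilyl)oxy]-1-(4-hydroxyphenyl)propan-2-yl}oxy)-3,5-dimethoxyphenyl]-5,7-dihydroxy-4H-chromen-4-one | COc1cc(-c2cc(=O)c3c(O)cc(O)cc3o2)cc(OC)c1O[C@@H](CO[Si](C)(C)C(C)(C)C)[C@@H](O[Si](C)(C)C(C)(C)C)c1ccc(O)cc1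
F3 | step 5 | 1-[(R)-4-benzyl-2-thioxo-1,3-thiazolidin-3-yl]-2-(4-bromo-2,6-dimethoxyphenoxy)ethan-1-one | COc1cc(Br)cc(OC)c1OCC(=O)N1[C@H](Cc2ccccc2)CSC1=S
F4 | step 5 | (2R,3S)-1-[(R)-4-benzyl-2-thioxo-1,3-thiazolidin-3-yl]-3-[4-(benzyloxy)phenyl]-2-(4-bromo-2,6-dimethoxyphenoxy)-3-hydroxypropan-1-one | COc1cc(Br)cc(OC)c1O[C@@H](C(=O)N1[C@H](Cc2ccccc2)CSC1=S)[C@@H](O)c1ccc(OCc2ccccc2)cc1
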